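Units A, B and C are the three guaianolides in the order of the target SMILES (guaiane numbering in each). The route rests on cutting the C2A–C4B bond of ring R1 (C4B, C15B, C14A, C10A, C1A, C2A), whose spiro carbon C4B lies α to the C3B ketone: with the enone double bond moved to C1A=C10A this ring is a 4-acylcyclohexene. One Claisen ring contraction makes that bond, closes R1 and sets the quaternary centre C4B against the facial bias of unit B by chirality transfer from C10A. The precursor is a spiro 2-vinyl-3,4-dihydro-2H-pyran: enol ether oxygen on C10A, C1A=C2A as the vinyl group.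

Key step: step 8

Remarks on the chemistry (assumptions)
- α is the face of a guaianolide unit that carries its H5 (and H1); β is the opposite face.
- The allylic hydroxylation of 1 is taken to give the 3α-alcohol; this configuration is irrelevant because the carbinol is oxidised in steps 2 and 6.
- Unit A enters the cycloaddition with C3 as a silyl ether and C4=C15 intact, so no thiol, selenium or amine mask has to be put on and taken off beside the α-methylene lactones.
- The rearrangement substrate 9 is used as the single C10A epimer (oxygen α), purified at the stage of 5.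
- The C2B centre of 14 is drawn as expected for α-face attack on the diene; it is erased in step 11.

Step 1
Reactants: 1 dehydrocostus lactone
Product: 2 3-epizaluzanin C
Conditions: SeO2 (0.3 equiv), t-BuOOH, CH2Cl2, rt
Reagents that add atoms: tert-butyl hydroperoxide, CC(C)(C)OO (terminal oxygen source); selenium dioxide, O=[Se]=O (oxygen carrier)
Why: Riley allylic oxidation (ene reaction at C4=C15, then [2,3]-sigmatropic shift) should hydroxylate the ring methylene C3 with retention of the exocyclic alkene, oxygen arriving on the convex α face, a centre that is later erased.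

Step 2
Reactants: 2 3-epizaluzanin C
Product: 3 dehydrozaluzanin C
Conditions: Dess–Martin periodinane, CH2Cl2, 0 °C to rt
Reagents that add atoms: none
Why: Dess–Martin oxidation of the secondary allylic alcohol should give the exocyclic enone under neutral conditions that leave the α-methylene lactone and the C10=C14 alkene untouched.

Step 3
Reactants: 2 3-epizaluzanin C
Product: 4 3-epizaluzanin C tert-butyldimethylsilyl ether
Conditions: TBSCl, imidazole, DMF, rt
Reagents that add atoms: tert-butyldimethylsilyl chloride, CC(C)(C)[Si](C)(C)Cl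
Why: Standard silylation of a secondary alcohol keeps unit A free of any enone, and the allylic silyloxy group deactivates and shields C4A=C15A so that C10A=C14A is the most nucleophilic alkene.

Step 4
Reactants: 3 dehydrozaluzanin C; 4 3-epizaluzanin C tert-butyldimethylsilyl ether
Product: 5 A–B spiro-dihydropyran silyl ether
Conditions: 3, Me2AlCl (2.2 equiv), CH2Cl2, −78 °C; then 4 (2.5 equiv), −78 to −30 °C
Reagents that add atoms: none
Why: In this Lewis-acid-promoted inverse-electron-demand hetero-Diels–Alder reaction the s-cis-locked, aluminium-complexed enone of 3 should be attacked at C15B by the terminal carbon C14A of the unhindered 1,1-dialkyl alkene, and the enolate oxygen should close on the tertiary C10A from the convex α face (the side of H1A), which sets the only new stereocentre.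

Step 5
Reactants: 5 A–B spiro-dihydropyran silyl ether
Product: 6 A–B spiro-dihydropyran 3A-alcohol
Conditions: HF·pyridine, pyridine, THF, 0 °C
Reagents that add atoms: none
Why: Fluoride-mediated desilylation in a pyridine-buffered medium should free the C3A alcohol without hydrolysing the tetrasubstituted enol ether or adding to the α-methylene lactones.

Step 6
Reactants: 6 A–B spiro-dihydropyran 3A-alcohol
Product: 7 A–B spiro-dihydropyran 3A-ketone
Conditions: Dess–Martin periodinane, pyridine, CH2Cl2, 0 °C to rt
Reagents that add atoms: none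
Why: Buffered Dess–Martin oxidation of the allylic alcohol should give the exocyclic enone of unit A, conditions under which cyclic enol ethers survive.

Step 7
Reactants: 7 A–B spiro-dihydropyran 3A-ketone
Product: 9 A–B spiro-dihydropyran dienone (Claisen precursor), via trimethylsilyl dienol ether 8 (not isolated)
Conditions: LiN(SiMe3)2, Me3SiCl, THF, −78 °C; then Pd(OAc)2, MeCN, rt
Reagents that add atoms: none
Why: In this Saegusa–Ito oxidation C2A is the only enolisable position of the only ketone, so kinetic silylation gives 8, and palladation at C2A with β-hydride elimination of H1A should install C1A=C2A, the vinyl group on the pyran carbon C10A.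

Step 8
Reactants: 9 A–B spiro-dihydropyran dienone (Claisen precursor)
Product: 10 A–B spiro dimer in its deconjugated enone form
Conditions: 1,2-dichlorobenzene (0.005 M), BHT (cat.), 2,6-di-tert-butyl-4-methylpyridine (cat.), sealed tube, 170 °C
Reagents that add atoms: none
Why: Heating lets the allyl vinyl ether C4B=C3B–O–C10A–C1A=C2A undergo a concerted [3,3] sigmatropic (Claisen) shift: C2A–C4B forms while O–C10A breaks, the enol ether becomes the C3B ketone and the alkene moves to C1A=C10A. The closest known reaction type is the thermal Claisen ring contraction of 2-alkenyl-3,4-dihydro-2H-pyrans to 4-acylcyclohexenes. Ring R1 is closed by contraction of the pyran, not by an end-to-end cyclisation, through a boat transition state shaped like bicyclo[2.2.2]octene with C10A and C4B as bridgeheads and O–C3B, C14A–C15B and C1A=C2A as bridges. C4B is controlled by the C10A stereocentre, whose C1A arm sits on one face of the pyran so that C2A must bond to the β face of unit B (anti to H5B) against that unit's own preference, and C2A is controlled by the suprafacial course over the allyl unit (new bond on the α face of unit A, from which the oxygen departs). The step needs the intramolecular shift to outrun retro-hetero-Diels–Alder cleavage with recombination and acid-induced migration of the enol ether double bond, which is secured by the tertiary allylic C10A–O bond, the enforced proximity of C2A and C4B in the spiro system, high dilution and a base-buffered medium. No Lewis acid is used because complexation of the C3A dienone would make C1A, not C2A, the carbon that the enol ether attacks.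

Step 9
Reactants: 10 A–B spiro dimer in its deconjugated enone form
Product: 11 A–B spiro dimer as conjugated dienone
Conditions: DBU (0.2 equiv), CH2Cl2, 0 °C
Reagents that add atoms: none
Why: Base-mediated isomerisation of a β,γ-unsaturated ketone through the cross-conjugated dienolate should remove the doubly activated H2A and reprotonate C10A from the convex α face, anti to the C5B arm of the spiro centre that covers the β face, giving H10A α (cis to H5A), which is also expected to be the more stable epimer.

Step 10
Reactants: 11 A–B spiro dimer as conjugated dienone; 3 dehydrozaluzanin C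
Product: 14 A–B–C Diels–Alder adduct, via unit B trimethylsilyl enol ether 12 (not isolated), via unit B dienone diene 13 (not isolated)
Conditions: LiN(SiMe3)2, Me3SiCl, THF, −78 °C; then 3 (5 equiv), Pd(OAc)2, MeCN, rt, argon
Reagents that add atoms: none
Why: Kinetic deprotonation with in situ silylation should take an α-hydrogen at C2B of the only saturated ketone faster than a γ-hydrogen of the unit A dienone, Saegusa–Ito oxidation of 12 gives the s-cis diene 13 (C2B=C1B–C10B=C14B), and excess 3 intercepts it in a Diels–Alder reaction (C2B–C4C and C14B–C15C) on the convex α face of its exocyclic enone, which sets the spiro centre C4C.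

Step 11
Reactants: 14 A–B–C Diels–Alder adduct
Product: 16 ainsliatrimer A, via C10B hydroperoxide 15 (not isolated)
Conditions: O2 (1 atm), Et3N, MeCN, 0 °C to rt; then P(OEt)3, 0 °C
Reagents that add atoms: dioxygen, O=O
Why: Base-promoted autoxidation (γ-hydroxylation) of the β,γ-unsaturated ketone of unit B should oxygenate the dienolate at C10B on the β face, anti to the C5C arm of spiro centre C4C, and phosphite reduction of 15 gives the tertiary alcohol with the C1B=C2B enone, while the much less acidic H10A of the conjugated unit A is not removed by the weak base.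

Compound list
1 | dehydrocostus lactone (natural enantiomer; H1α, H5α, H6β, H7α; methylenes on C4, C10, C11) | C=C1CC[C@H]2C(=C)CC[C@H]3C(=C)C(=O)O[C@@H]3[C@H]21 | starting material
2 | 3-epizaluzanin C (3α-hydroxy derivative of 1) | C=C1[C@H](O)C[C@H]2C(=C)CC[C@H]3C(=C)C(=O)O[C@@H]3[C@H]21 | intermediate
3 | dehydrozaluzanin C (3-oxo derivative of 1; source of units B and C) | C=C1C(=O)C[C@H]2C(=C)CC[C@H]3C(=C)C(=O)O[C@@H]3[C@H]21 | intermediate
4 | 3-epizaluzanin C tert-butyldimethylsilyl ether (3α-OTBS; unit A) | C=C1[C@H](O[Si](C)(C)C(C)(C)C)C[C@H]2C(=C)CC[C@H]3C(=C)C(=O)O[C@@H]3[C@H]21 | intermediate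
5 | A–B spiro-dihydropyran silyl ether (pyran O–C3B=C4B–C15B–C14A–C10A; spiro C10A with O α and C14A β; unit A 3α-OTBS, C4=C15, H1α) | C=C1[C@H](O[Si](C)(C)C(C)(C)C)C[C@@H]2[C@H]1[C@H]3OC(=O)C(=C)[C@@H]3CC[C@]24CCC5=C(O4)C[C@H]6C(=C)CC[C@H]7C(=C)C(=O)O[C@@H]7[C@@H]56 | intermediate
6 | A–B spiro-dihydropyran 3A-alcohol (3α-OH) | C=C1[C@H](O)C[C@@H]2[C@H]1[C@H]3OC(=O)C(=C)[C@@H]3CC[C@]24CCC5=C(O4)C[C@H]6C(=C)CC[C@H]7C(=C)C(=O)O[C@@H]7[C@@H]56 | intermediate
7 | A–B spiro-dihydropyran 3A-ketone (unit A exocyclic enone, C2A methylene, H1A α) | C=C1C(=O)C[C@@H]2[C@H]1[C@H]3OC(=O)C(=C)[C@@H]3CC[C@]24CCC5=C(O4)C[C@H]6C(=C)CC[C@H]7C(=C)C(=O)O[C@@H]7[C@@H]56 | intermediate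
8 | trimethylsilyl dienol ether of 7 (C2A=C3A–OSiMe3, C4A=C15A) | C=C1C(O[Si](C)(C)C)=C[C@@H]2[C@H]1[C@H]3OC(=O)C(=C)[C@@H]3CC[C@]24CCC5=C(O4)C[C@H]6C(=C)CC[C@H]7C(=C)C(=O)O[C@@H]7[C@@H]56 | intermediate
9 | A–B spiro-dihydropyran dienone, the Claisen precursor (2-vinyl-3,4-dihydro-2H-pyran; unit A C1A=C2A, C3A=O, C4A=C15A; O on C10A α) | C=C1C(=O)C=C2[C@H]1[C@H]3OC(=O)C(=C)[C@@H]3CC[C@]24CCC5=C(O4)C[C@H]6C(=C)CC[C@H]7C(=C)C(=O)O[C@@H]7[C@@H]56 | intermediate
10 | A–B spiro dimer, deconjugated enone form (C2A–C4B bond; C1A=C10A; H2A β; at C4B the C2A branch is β, anti to H5B) | C=C1C(=O)[C@H]2C3=C(CC[C@H]4C(=C)C(=O)O[C@@H]4[C@@H]13)CC[C@@]21C(=O)C[C@H]2C(=C)CC[C@H]3C(=C)C(=O)O[C@@H]3[C@H]21 | intermediate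
11 | A–B spiro dimer, conjugated dienone (C1A=C2A; H10A α) | C=C1C(=O)C2=C3[C@H](CC[C@H]4C(=C)C(=O)O[C@@H]4[C@@H]13)CC[C@@]21C(=O)C[C@H]2C(=C)CC[C@H]3C(=C)C(=O)O[C@@H]3[C@H]21 | intermediate
12 | unit B trimethylsilyl enol ether of 11 (C2B=C3B–OSiMe3) | C=C1C(=O)C2=C3[C@H](CC[C@H]4C(=C)C(=O)O[C@@H]4[C@@H]13)CC[C@@]21C(O[Si](C)(C)C)=C[C@H]2C(=C)CC[C@H]3C(=C)C(=O)O[C@@H]3[C@H]21 | intermediate
13 | A–B dimer with unit B dienone diene (C3B=O, C2B=C1B, C10B=C14B) | C=C1C(=O)C2=C3[C@H](CC[C@H]4C(=C)C(=O)O[C@@H]4[C@@H]13)CC[C@@]21C(=O)C=C2C(=C)CC[C@H]3C(=C)C(=O)O[C@@H]3[C@H]21 | intermediate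
14 | A–B–C Diels–Alder adduct (C2B–C4C and C14B–C15C bonds; C1B=C10B; H2B β; at C4C the C2B branch is α) | C=C1C(=O)C2=C3[C@H](CC[C@H]4C(=C)C(=O)O[C@@H]4[C@@H]13)CC[C@@]21C(=O)[C@H]2C3=C(CC[C@H]4C(=C)C(=O)O[C@@H]4[C@@H]13)CC[C@]21C(=O)C[C@H]2C(=C)CC[C@H]3C(=C)C(=O)O[C@@H]3[C@H]21 | intermediate
15 | C10B hydroperoxide (10β-OOH; C1B=C2B enone) | C=C1C(=O)C2=C3[C@H](CC[C@H]4C(=C)C(=O)O[C@@H]4[C@@H]13)CC[C@@]21C(=O)C2=C3[C@H]1[C@H]1OC(=O)C(=C)[C@@H]1CC[C@@]3(OO)CC[C@]21C(=O)C[C@H]2C(=C)CC[C@H]3C(=C)C(=O)O[C@@H]3[C@H]21 | intermediate
16 | ainsliatrimer A | C=C1C(=O)C2=C3[C@H](CC[C@H]4C(=C)C(=O)O[C@@H]4[C@@H]13)CC[C@@]21C(=O)C2=C3[C@H]1[C@H]1OC(=O)C(=C)[C@@H]1CC[C@@]3(O)CC[C@]21C(=O)C[C@H]2C(=C)CC[C@H]3C(=C)C(=O)O[C@@H]3[C@H]21 | target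

Total step count: 11
Longest linear sequence: 10 steps (1, 3, 4, 5, 6, 7, 8, 9, 10, 11 from dehydrocostus lactone)

Steps most likely to fail

Step 8. The boat rearrangement has to bring C2A onto the concave β face of unit B, and its thermal barrier may not be reached before the dienone and the α-methylene lactones decompose; cleavage of the pyran back into two halves may also compete. The fallback sets out from 9 and comes back at 10. It runs the rearrangement on the C3A carbinol, so that the allyl unit is no longer part of an enone and a charge-accelerated shift at low temperature becomes possible. Luche reduction of 9 (NaBH4, CeCl3·7H2O, MeOH, −78 °C) should give the bis-allylic spiro-dihydropyran 3A-carbinol F1 (drawn as the 3β-alcohol from hydride attack on the convex face; either epimer serves). Me2AlCl (4 equiv, CH2Cl2, −78 to 0 °C) turns it into the aluminium alkoxide and should promote the same Claisen ring contraction, with the same chirality transfer from C10A, to the A–B spiro dimer 3A-carbinol F2. Dess–Martin oxidation (pyridine, CH2Cl2) then returns ketone 10.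

Step 4. The zwitterionic intermediate may lose a proton (ene-type course) in place of closing the ring, the enone may attack C4A=C15A, or the oxygen may close on the β face of C10A. The fallback sets out from 3 and 4 and comes back at 5. It builds the pyran in two stages. A deliberate Me2AlCl-promoted ene reaction (CH2Cl2, −20 to 0 °C) should give the δ,ε-unsaturated ketone, ene adduct F3 (C14A–C15B bond, C9A=C10A alkene, C4B–H; both C4B epimers converge). Catalytic Tf2NH (5 mol%, CH2Cl2, −20 °C) then protonates C9A and lets the enol oxygen of the C3B ketone add to the tertiary C10A cation, a cycloisomerisation of a δ,ε-unsaturated ketone to a 2,2-disubstituted dihydropyran under thermodynamic control of C10A, to give 5.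

Step 10. The amide base may attack unit A (γ-deprotonation at C10A or C5A, the latter with opening of the lactone by β-elimination), or the diene may consume itself by cycloaddition to the exocyclic enone of a second molecule. The fallback sets out from 11 and comes back at 14. IBX (DMSO/fluorobenzene, 65 °C, high dilution) dehydrogenates the saturated unit B ketone through its enol by single-electron transfer, with neither enolate nor silyl enol ether, and should give diene 13 directly. After removal of the oxidant, 13 is combined at once with excess 3 (CH2Cl2, rt, concentrated) to give 14. No new compound arises on this detour (F0).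

Further compounds
F1 | step 8 | A–B spiro-dihydropyran 3A-carbinol (3β-OH; C1A=C2A, C4A=C15A) | C=C1[C@@H](O)C=C2[C@H]1[C@H]3OC(=O)C(=C)[C@@H]3CC[C@]24CCC5=C(O4)C[C@H]6C(=C)CC[C@H]7C(=C)C(=O)O[C@@H]7[C@@H]56
F2 | step 8 | A–B spiro dimer 3A-carbinol (3β-OH; C2A–C4B bond, C1A=C10A) | C=C1[C@@H](O)[C@H]2C3=C(CC[C@H]4C(=C)C(=O)O[C@@H]4[C@@H]13)CC[C@@]21C(=O)C[C@H]2C(=C)CC[C@H]3C(=C)C(=O)O[C@@H]3[C@H]21
F3 | step 4 | ene adduct (C14A–C15B bond, C9A=C10A, C4B–H with the side chain α, unit A 3α-OTBS) | C=C1[C@H](O[Si](C)(C)C(C)(C)C)C[C@H]2C(CC[C@@H]4C(=O)C[C@H]5C(=C)CC[C@H]6C(=C)C(=O)O[C@@H]6[C@H]54)=CC[C@H]3C(=C)C(=O)O[C@@H]3[C@H]21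
F0 | step 10 | none | none
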